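## Retrosynthetic overview

1. Target ⇐ protected 15-oxo-16-ene (Luche reduction, then global deprotection) ⇐ C15 allylic oxidation of a tetracycle whose ring D is closed last by C8-enolate alkylation (C8–C15).
2. Tetracycle ⇐ spiro δ-lactone with C8=C9; C9–H comes from SmI2 conjugate reduction, and the isopropenyl group becomes the allyl chloride.
3. Key step: the C9–C10 bond and quaternary C10 arise from a denitrative radical 1,2-alkenyl shift (C9 moves from C20 to C10) in a tertiary β-silyloxy nitro compound; C20–OH then lactonises onto the C7 ester.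
4. Shift precursor ⇐ nitro-aldol union (C10–C20) of a ring A nitrocyclohexane with a ring C formyl enoate. Ring A comes from isobutyraldehyde and a nitroalkene (Michael, allylation, intramolecular Henry); ring C from cyclohexenone (Rh-catalysed conjugate addition).
5. Ring order: A and C separately, then the lactone ring, then D.

Note on numbering: C-numbers are the ent-kaurane positions of the target (C7 lactone carbonyl, C20 lactone CH2, C6 aldehyde carbon, C15 carbinol, C16=C17 exocyclic alkene). The target SMILES corresponds to 1S,3R,5R,8S,9S,10S,13R,15R.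

## Route

Step 1
Reactants: 1 2,2-dimethoxyacetaldehyde; 2 nitromethane
Product: 4 (E)-3,3-dimethoxy-1-nitroprop-1-ene, via nitro alcohol 3 (not isolated)
Conditions: Et3N (0.1 equiv), THF, 0 °C; then MsCl, Et3N, CH2Cl2, −20 °C
Reagents that add atoms: none
Why: Henry (nitro-aldol) addition followed by mesylation and E1cB elimination gives the conjugated nitroalkene in its thermodynamically favoured E geometry, and no stereocentre survives.

Step 2
Reactants: 4 (E)-3,3-dimethoxy-1-nitroprop-1-ene; 5 2-methylpropanal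
Product: 6 (3R)-3-(dimethoxymethyl)-2,2-dimethyl-4-nitrobutanal
Conditions: chiral primary amine–thiourea catalyst (trans-cyclohexane-1,2-diamine derived, enantiomer giving the 3R adduct, 10 mol%), H2O (5 equiv), CH2Cl2, 23 °C
Reagents that add atoms: none
Why: Organocatalytic enamine Michael addition of an α,α-disubstituted aldehyde to a nitroalkene, in which the thiourea binds the nitro group and the enamine attacks one nitroalkene face, sets C5 (R) next to the new gem-dimethyl carbon C4.

Step 3
Reactants: 6 (3R)-3-(dimethoxymethyl)-2,2-dimethyl-4-nitrobutanal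
Product: 7 (4R,6R)-6-(dimethoxymethyl)-5,5-dimethyl-7-nitrohept-1-en-4-ol
Conditions: allylB(pin), (R)-TRIP phosphoric acid (5 mol%, enantiomer chosen to give the 4R alcohol), PhMe, −30 °C
Reagents that add atoms: allylboronic acid pinacol ester, C=CCB1OC(C)(C)C(C)(C)O1
Why: Chiral phosphoric acid-catalysed allylboration through a closed chair transition state lets the catalyst choose the face of the neopentyl aldehyde and sets C3 (R), the allyl group supplying C2 and C1.

Step 4
Reactants: 7 (4R,6R)-6-(dimethoxymethyl)-5,5-dimethyl-7-nitrohept-1-en-4-ol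
Product: 8 tert-butyl{[(4R,6R)-6-(dimethoxymethyl)-5,5-dimethyl-7-nitrohept-1-en-4-yl]oxy}dimethylsilane
Conditions: t-BuMe2SiOTf, 2,6-lutidine, CH2Cl2, −78 °C
Reagents that add atoms: tert-butyldimethylsilyl trifluoromethanesulfonate, CC(C)(C)[Si](C)(C)OS(=O)(=O)C(F)(F)F
Why: Silyl ether formation with a silyl triflate protects the hindered C3 hydroxyl, which is the oxygen that must stay unacylated to the end, and no stereocentre is touched.

Step 5
Reactants: 8 tert-butyl{[(4R,6R)-6-(dimethoxymethyl)-5,5-dimethyl-7-nitrohept-1-en-4-yl]oxy}dimethylsilane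
Product: 10 (1S,2S,3R,5R)-5-[(tert-butyldimethylsilyl)oxy]-3-(dimethoxymethyl)-4,4-dimethyl-2-nitrocyclohexan-1-ol, via nitro aldehyde 9 (not isolated)
Conditions: O3, CH2Cl2/MeOH, −78 °C; Me2S; then Et3N (0.2 equiv), THF, 0 to 23 °C
Reagents that add atoms: ozone, [O-][O+]=O
Why: Ozonolysis unmasks the C1 aldehyde and a reversible intramolecular Henry reaction closes ring A, equilibration through the nitronate and retro-Henry placing OH, NO2, OSi and the acetal-bearing carbon all equatorial, which sets C1 (S) cis to O3 and to C6.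

Step 6
Reactants: 11 cyclohex-2-en-1-one
Product: 12 (3R)-3-(prop-1-en-2-yl)cyclohexan-1-one
Conditions: K[CH2=C(Me)BF3], [Rh(cod)2]PF6 (3 mol%), (R)-BINAP, PhMe/H2O, 105 °C
Reagents that add atoms: potassium isopropenyltrifluoroborate K[CH2=C(Me)BF3], [K+].C=C(C)[B-](F)(F)F
Why: Rhodium-catalysed asymmetric conjugate addition (Hayashi–Miyaura type) of an alkenyl trifluoroborate, in which the BINAP-bound rhodium alkenyl selects one enone face, sets C13 (R).

Step 7
Reactants: 12 (3R)-3-(prop-1-en-2-yl)cyclohexan-1-one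
Product: 13 (2E,5R)-2-[(dimethylamino)methylidene]-5-(prop-1-en-2-yl)cyclohexan-1-one
Conditions: Me2NCH(OMe)2, PhMe, 100 °C
Reagents that add atoms: N,N-dimethylformamide dimethyl acetal, COC(OC)N(C)C
Why: Condensation of the ketone with an amide acetal gives the enaminone at the less hindered α-methylene (the future C9), away from the C13 substituent, and adds the future C20.

Step 8
Reactants: 13 (2E,5R)-2-[(dimethylamino)methylidene]-5-(prop-1-en-2-yl)cyclohexan-1-one
Product: 14 (4R)-2-bromo-4-(prop-1-en-2-yl)cyclohex-1-ene-1-carbaldehyde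
Conditions: (COBr)2, CH2Cl2, 0 °C; then H2O, NaHCO3
Reagents that add atoms: oxalyl bromide, O=C(Br)C(=O)Br; water, O
Why: Vinylogous Vilsmeier-type activation, in which O-acylation of the enaminone and bromide addition–elimination give a β-bromo iminium salt that is hydrolysed, puts bromine on the former carbonyl carbon C8 and leaves the aldehyde on C9 without exposing the isopropenyl group to a free Vilsmeier reagent.

Step 9
Reactants: 14 (4R)-2-bromo-4-(prop-1-en-2-yl)cyclohex-1-ene-1-carbaldehyde
Product: 15 methyl (5R)-2-formyl-5-(prop-1-en-2-yl)cyclohex-1-ene-1-carboxylate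
Conditions: PdCl2(PPh3)2 (5 mol%), CO (1 atm), MeOH, Et3N, DMF, 60 °C
Reagents that add atoms: carbon monoxide, [C-]#[O+]; methanol, CO
Why: Palladium-catalysed alkoxycarbonylation (oxidative addition of the activated vinyl bromide, CO insertion, methanolysis) installs C7 as the methyl ester.

Step 10
Reactants: 10 ring A nitro alcohol (1S,2S,3R,5R)-5-[(tert-butyldimethylsilyl)oxy]-3-(dimethoxymethyl)-4,4-dimethyl-2-nitrocyclohexan-1-ol; 15 methyl (5R)-2-formyl-5-(prop-1-en-2-yl)cyclohex-1-ene-1-carboxylate
Product: 17 tertiary nitro aldol bis(triethylsilyl) ether joining C10 of ring A to C20 on C9 of the enoate (both epimers at C10 and C20), via silyl nitronate 16 (not isolated)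
Conditions: Et3SiCl, DBU, CH2Cl2, 0 to 23 °C; then 15, Bu4NF (0.1 equiv), THF, −78 °C
Reagents that add atoms: chlorotriethylsilane, CC[Si](Cl)(CC)CC
Why: Fluoride-catalysed nitro-aldol addition of a silyl nitronate to the aldehyde (silyl variant of the Henry reaction) forms the C10–C20 bond with silyl transfer to the new alkoxide, which blocks retro-addition and butenolide formation, and the two new stereocentres are erased in step 11.

Step 11
Reactants: 17 tertiary nitro aldol bis(triethylsilyl) ether
Product: 18 methyl (5R)-5-(prop-1-en-2-yl)cyclohex-1-ene-1-carboxylate carrying at C9 the quaternary C10 of ring A, C10 also bearing CH2OSiEt3 (C20)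
Conditions: Bu3SnH (slow addition), AIBN, PhH, 80 °C
Reagents that add atoms: none
Why: Proposed new method: tin-radical denitration of the tertiary nitro group gives the C10 radical, which adds 3-exo to C9 of the neighbouring enoate (polarity-matched, giving an ester-stabilised cyclopropylcarbinyl radical) and reopens toward the α-silyloxy radical at C20 that Bu3SnH quenches, a net 1,2-alkenyl shift from C20 to C10 whose closest known relatives are radical 1,2-vinyl (neophyl-type, Dowd–Beckwith-like) migrations and tin hydride denitrations of tertiary nitroalkanes, and C9 bonds to the planar C10 radical on the face anti to the axial C4 methyl, which sets the quaternary centre.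

Step 12
Reactants: 18 C10-quaternary enoate with C20 as CH2OSiEt3
Product: 20 spiro α,β-unsaturated δ-lactone (C7(=O)–O–C20, C8=C9) with C1–OSiEt3 and C3–OSi(t-Bu)Me2 and the C6 dimethyl acetal, via hydroxy ester 19 (not isolated)
Conditions: PPTS, MeOH, 0 °C; then PPTS, PhMe, 60 °C
Reagents that add atoms: none
Why: Selective methanolysis of the primary silyl ether and acid-catalysed lactonisation of the Z-configured δ-hydroxy enoate (intramolecular transesterification) close the 7,20-lactone.

Step 13
Reactants: 20 spiro α,β-unsaturated δ-lactone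
Product: 21 saturated spiro δ-lactone with C9–H (C8 as an epimer mixture)
Conditions: SmI2, HMPA, MeOH, THF, −78 to 0 °C
Reagents that add atoms: none
Why: Single-electron conjugate reduction of the unsaturated lactone by samarium diiodide, with stereoelectronically controlled axial protonation at C9 of the ring C half-chair that holds the isopropenyl group equatorial, sets C9 (H cis to the C13 substituent, C10 trans) and leaves C8 as an epimer mixture that is planarised in step 15.

Step 14
Reactants: 21 saturated spiro δ-lactone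
Product: 22 allyl chloride (C13 side chain now 3-chloroprop-1-en-2-yl)
Conditions: NCS, PhSeCl (0.1 equiv), CH2Cl2, 23 °C
Reagents that add atoms: N-chlorosuccinimide, O=C1CCC(=O)N1Cl
Why: Selenium-catalysed ene-type allylic chlorination of the 1,1-disubstituted alkene converts the isopropenyl group into a 2-substituted allyl chloride and touches no stereocentre.

Step 15
Reactants: 22 allyl chloride
Product: 23 tetracyclic 16-methylene lactone (rings A, C and D complete; C15 is CH2)
Conditions: LiN(SiMe3)2, THF/DMPU, −78 to 0 °C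
Reagents that add atoms: none
Why: Intramolecular lactone-enolate alkylation (5-exo-tet SN2 on the allylic chloride) closes ring D, and because the tether on C13 can reach only one face of the C8 enolate it sets the quaternary centre C8 and the bicyclo[3.2.1]octane.

Step 16
Reactants: 23 tetracyclic 16-methylene lactone
Product: 25 C1 acetate of the tetracycle, via C1 alcohol 24 (not isolated)
Conditions: HF·pyridine, pyridine, THF, 0 °C; then Ac2O, DMAP, Et3N, CH2Cl2, 23 °C
Reagents that add atoms: acetic anhydride, CC(=O)OC(C)=O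
Why: Buffered fluoride cleaves the triethylsilyl ether much faster than the tert-butyldimethylsilyl ether, and DMAP-catalysed acylation of the only free hydroxyl installs the C1 acetate with retention.

Step 17
Reactants: 25 C1 acetate of the tetracycle
Product: 27 16-methylene-15-ketone (enone), via C15 allylic alcohol 26 (not isolated)
Conditions: SeO2 (0.5 equiv), t-BuOOH, CH2Cl2, 23 °C; then Dess–Martin periodinane, NaHCO3, CH2Cl2, 0 °C
Reagents that add atoms: selenium dioxide, O=[Se]=O; tert-butyl hydroperoxide, CC(C)(C)OO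
Why: SeO2 allylic oxidation (ene reaction then 2,3-sigmatropic shift) attacks the only allylic methylene, C15, and Dess–Martin oxidation converges both C15 epimers on the enone.

Step 18
Reactants: 27 16-methylene-15-ketone
Product: 28 15R allylic alcohol (target with C3–OSi(t-Bu)Me2 and the C6 dimethyl acetal)
Conditions: NaBH4, CeCl3·7H2O, MeOH, −78 °C
Reagents that add atoms: none
Why: Luche 1,2-reduction delivers hydride to the C15 carbonyl from the face of the C14 methylene bridge, away from the axial C11–H that shields the other face, and so gives the 15R alcohol.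

Step 19
Reactants: 28 15R allylic alcohol
Product: 29 target CNP0536233.1
Conditions: HF (48% aq.), MeCN, 0 to 23 °C
Reagents that add atoms: water, O
Why: Aqueous HF cleaves the silyl ether and hydrolyses the dimethyl acetal in one operation under non-basic conditions, so the C3 hydroxyl and the C6 aldehyde appear while C5, the acetate and the allylic alcohol stay untouched.

## Compound list

1 | 2,2-dimethoxyacetaldehyde | COC(OC)C=O | starting material
2 | nitromethane | C[N+](=O)[O-] | starting material
3 | 1,1-dimethoxy-3-nitropropan-2-ol (racemic, not isolated) | COC(OC)C(O)C[N+](=O)[O-] | intermediate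
4 | (E)-3,3-dimethoxy-1-nitroprop-1-ene | COC(OC)/C=C/[N+](=O)[O-] | intermediate
5 | 2-methylpropanal (isobutyraldehyde) | CC(C)C=O | starting material
6 | (3R)-3-(dimethoxymethyl)-2,2-dimethyl-4-nitrobutanal | O=CC(C)(C)[C@H](C[N+](=O)[O-])C(OC)OC | intermediate
7 | (4R,6R)-6-(dimethoxymethyl)-5,5-dimethyl-7-nitrohept-1-en-4-ol | C=CC[C@@H](O)C(C)(C)[C@H](C[N+](=O)[O-])C(OC)OC | intermediate
8 | tert-butyl{[(4R,6R)-6-(dimethoxymethyl)-5,5-dimethyl-7-nitrohept-1-en-4-yl]oxy}dimethylsilane | C=CC[C@@H](O[Si](C)(C)C(C)(C)C)C(C)(C)[C@H](C[N+](=O)[O-])C(OC)OC | intermediate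
9 | (3R,5R)-3-[(tert-butyldimethylsilyl)oxy]-5-(dimethoxymethyl)-4,4-dimethyl-6-nitrohexanal (not isolated) | O=CC[C@@H](O[Si](C)(C)C(C)(C)C)C(C)(C)[C@H](C[N+](=O)[O-])C(OC)OC | intermediate
10 | (1S,2S,3R,5R)-5-[(tert-butyldimethylsilyl)oxy]-3-(dimethoxymethyl)-4,4-dimethyl-2-nitrocyclohexan-1-ol (ring A; ring carbons 1 to 6 are C1, C10, C5, C4, C3, C2) | O[C@H]1C[C@@H](O[Si](C)(C)C(C)(C)C)C(C)(C)[C@@H](C(OC)OC)[C@@H]1[N+](=O)[O-] | intermediate
11 | cyclohex-2-en-1-one | O=C1C=CCCC1 | starting material
12 | (3R)-3-(prop-1-en-2-yl)cyclohexan-1-one | CC(=C)[C@H]1CC(=O)CCC1 | intermediate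
13 | (2E,5R)-2-[(dimethylamino)methylidene]-5-(prop-1-en-2-yl)cyclohexan-1-one | CN(C)/C=C1\CC[C@@H](C(C)=C)CC1=O | intermediate
14 | (4R)-2-bromo-4-(prop-1-en-2-yl)cyclohex-1-ene-1-carbaldehyde | O=CC1=C(Br)C[C@H](C(C)=C)CC1 | intermediate
15 | methyl (5R)-2-formyl-5-(prop-1-en-2-yl)cyclohex-1-ene-1-carboxylate | COC(=O)C1=C(C=O)CC[C@@H](C(C)=C)C1 | intermediate
16 | triethylsilyl nitronate of the O1-triethylsilyl ether of 10 (not isolated) | CC[Si](CC)(CC)O[C@H]1C[C@@H](O[Si](C)(C)C(C)(C)C)C(C)(C)[C@@H](C(OC)OC)C1=[N+]([O-])O[Si](CC)(CC)CC | intermediate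
17 | tertiary nitro aldol: ring A of 10 (C1–OSiEt3) bonded through C10 (bearing NO2) to C20H(OSiEt3), which sits on C9 of the enoate of 15; C1, C3, C5, C13 as in 10 and 15; mixture of epimers at C10 and C20, drawn without configuration there | CC[Si](CC)(CC)O[C@H]1C[C@@H](O[Si](C)(C)C(C)(C)C)C(C)(C)[C@@H](C(OC)OC)C1([N+](=O)[O-])C(O[Si](CC)(CC)CC)C1=C(C(=O)OC)C[C@H](C(C)=C)CC1 | intermediate
18 | 1,2-shift product: methyl (5R)-5-(prop-1-en-2-yl)cyclohex-1-ene-1-carboxylate whose C9 is bonded to quaternary C10 of ring A; C10 also bears CH2OSiEt3 (C20); C1–OSiEt3, C3–OSi(t-Bu)Me2, C5–CH(OMe)2; C10 configured as in the target | CC[Si](CC)(CC)OC[C@@]1(C2=C(C(=O)OC)C[C@H](C(C)=C)CC2)[C@@H](O[Si](CC)(CC)CC)C[C@@H](O[Si](C)(C)C(C)(C)C)C(C)(C)[C@H]1C(OC)OC | intermediate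
19 | hydroxy ester: 18 with free C20–OH (not isolated) | OC[C@@]1(C2=C(C(=O)OC)C[C@H](C(C)=C)CC2)[C@@H](O[Si](CC)(CC)CC)C[C@@H](O[Si](C)(C)C(C)(C)C)C(C)(C)[C@H]1C(OC)OC | intermediate
20 | spiro α,β-unsaturated δ-lactone (C7(=O)–O–C20, C8=C9) with C13-isopropenyl, C1–OSiEt3, C3–OSi(t-Bu)Me2, C5–CH(OMe)2 | CC(=C)[C@@H]1CCC2=C(C1)C(=O)OC[C@]23[C@@H](O[Si](CC)(CC)CC)C[C@@H](O[Si](C)(C)C(C)(C)C)C(C)(C)[C@H]3C(OC)OC | intermediate
21 | saturated spiro δ-lactone: 20 reduced at C8=C9, C9 as in the target, C8 both epimers (drawn without configuration at C8) | CC(=C)[C@@H]1CC[C@@H]2C(C1)C(=O)OC[C@]23[C@@H](O[Si](CC)(CC)CC)C[C@@H](O[Si](C)(C)C(C)(C)C)C(C)(C)[C@H]3C(OC)OC | intermediate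
22 | allyl chloride: 21 with the C13 side chain as 3-chloroprop-1-en-2-yl | ClCC(=C)[C@@H]1CC[C@@H]2C(C1)C(=O)OC[C@]23[C@@H](O[Si](CC)(CC)CC)C[C@@H](O[Si](C)(C)C(C)(C)C)C(C)(C)[C@H]3C(OC)OC | intermediate
23 | tetracycle: 15-deoxy target skeleton (C15 is CH2) with C1–OSiEt3, C3–OSi(t-Bu)Me2, C6 dimethyl acetal; C1, C3, C5, C8, C9, C10, C13 as in the target | C=C1[C@@H]2CC[C@@H]3[C@](C2)(C(=O)OC[C@]32[C@@H](O[Si](CC)(CC)CC)C[C@@H](O[Si](C)(C)C(C)(C)C)C(C)(C)[C@H]2C(OC)OC)C1 | intermediate
24 | 23 with free C1–OH (not isolated) | C=C1[C@@H]2CC[C@@H]3[C@](C2)(C(=O)OC[C@]32[C@@H](O)C[C@@H](O[Si](C)(C)C(C)(C)C)C(C)(C)[C@H]2C(OC)OC)C1 | intermediate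
25 | C1 acetate of the tetracycle (C15 is CH2; C3–OSi(t-Bu)Me2; C6 dimethyl acetal) | C=C1[C@@H]2CC[C@@H]3[C@](C2)(C(=O)OC[C@]32[C@@H](OC(C)=O)C[C@@H](O[Si](C)(C)C(C)(C)C)C(C)(C)[C@H]2C(OC)OC)C1 | intermediate
26 | C15 allylic alcohol of 25, both C15 epimers (not isolated; drawn without configuration at C15) | C=C1[C@@H]2CC[C@@H]3[C@](C2)(C(=O)OC[C@]32[C@@H](OC(C)=O)C[C@@H](O[Si](C)(C)C(C)(C)C)C(C)(C)[C@H]2C(OC)OC)C1O | intermediate
27 | 16-methylene-15-ketone (enone) with C1–OAc, C3–OSi(t-Bu)Me2, C6 dimethyl acetal | C=C1[C@@H]2CC[C@@H]3[C@](C2)(C(=O)OC[C@]32[C@@H](OC(C)=O)C[C@@H](O[Si](C)(C)C(C)(C)C)C(C)(C)[C@H]2C(OC)OC)C1=O | intermediate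
28 | 15R allylic alcohol: target with C3–OSi(t-Bu)Me2 and C6 as dimethyl acetal | C=C1[C@@H]2CC[C@@H]3[C@](C2)(C(=O)OC[C@]32[C@@H](OC(C)=O)C[C@@H](O[Si](C)(C)C(C)(C)C)C(C)(C)[C@H]2C(OC)OC)[C@@H]1O | intermediate
29 | CNP0536233.1: (1S,3R,5R,8S,9S,10S,13R,15R)-1-acetoxy-3,15-dihydroxy-6-oxo-6,7-seco-ent-kaur-16-en-7,20-olide (ent-kaurane numbering) | C=C1[C@@H]2CC[C@@H]3[C@](C2)(C(=O)OC[C@]32[C@@H](OC(C)=O)C[C@@H](O)C(C)(C)[C@H]2C=O)[C@@H]1O | target

## Step count and risk

Total step count: 19. Longest linear sequence: 15 steps (steps 1–5, then 10–19); ring C is made in steps 6–9.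

Steps most likely to fail:

Step 10 (nitro-aldol to a fully substituted nitro carbon next to two ring substituents). The addition may be slow or reversible, and a transient alkoxide could close onto the cis ester. The fallback changes the electrophile and the order of events. It sets out from 10 and from the bromo enal 14, which has no ester to trap an alkoxide. A reversible base-mediated Henry reaction (DBU, THF, 0 °C) followed by exhaustive silylation (Et3SiCl, imidazole, DMF) gives the bis(triethylsilyl) nitro-aldol vinyl bromide F1. Palladium-catalysed methoxycarbonylation of F1 (PdCl2(PPh3)2, CO, MeOH, Et3N, DMF, 60 °C) then installs C7 and comes back to the route at 17.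

Step 11 (the proposed radical 1,2-alkenyl shift). Direct reduction of the C10 radical, or an unfavourable equilibrium between the C10 and C20 radicals, would give unrearranged material. The fallback uses the ionic counterpart, which is known chemistry, and sets out from 17. Reduction of the tertiary nitro group with aluminium amalgam Al(Hg) in THF/H2O gives the tertiary amine F2. Diazotisation (NaNO2, AcOH/H2O, 0 °C) triggers a Tiffeneau–Demjanov-type deaminative semipinacol rearrangement in which C9 shifts from C20 to the C10 cation and the silyloxy carbon becomes a carbonyl, giving the C20 aldehyde F3. NaBH4 (MeOH, −40 °C) reduces the aldehyde to hydroxy ester 19, where the route is rejoined.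

Step 15 (ring D closure at a hindered lactone α-carbon, which needs the conformer with C10 and the side chain both axial). If the lithium enolate alkylation is sluggish, the fallback switches to a soft enolate equivalent and a π-allyl electrophile, and sets out from 22. KN(SiMe3)2 and t-BuMe2SiCl (THF, −78 °C) give the silyl ketene acetal F4. Pd2(dba)3 and dppe with Bu4N[Ph3SiF2] (THF, 23 °C) ionise the allylic chloride to the 2-substituted π-allyl palladium complex and release the enolate, and the intramolecular Tsuji–Trost alkylation closes ring D, coming back to the route at 23.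

Further compounds
F1 | step 10 | bis(triethylsilyl) nitro-aldol vinyl bromide: 17 with bromine on C8 in place of CO2Me (both epimers at C10 and C20) | CC[Si](CC)(CC)O[C@H]1C[C@@H](O[Si](C)(C)C(C)(C)C)C(C)(C)[C@@H](C(OC)OC)C1([N+](=O)[O-])C(O[Si](CC)(CC)CC)C1=C(Br)C[C@H](C(C)=C)CC1
F2 | step 11 | tertiary amine: 17 with NH2 on C10 in place of NO2 (both epimers at C10 and C20) | CC[Si](CC)(CC)O[C@H]1C[C@@H](O[Si](C)(C)C(C)(C)C)C(C)(C)[C@@H](C(OC)OC)C1(N)C(O[Si](CC)(CC)CC)C1=C(C(=O)OC)C[C@H](C(C)=C)CC1
F3 | step 11 | C20 aldehyde: 18 with CHO on C10 in place of CH2OSiEt3 | O=C[C@@]1(C2=C(C(=O)OC)C[C@H](C(C)=C)CC2)[C@@H](O[Si](CC)(CC)CC)C[C@@H](O[Si](C)(C)C(C)(C)C)C(C)(C)[C@H]1C(OC)OC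
F4 | step 15 | tert-butyldimethylsilyl ketene acetal of lactone 22 (C8=C7(OSi)) | ClCC(=C)[C@@H]1CC[C@@H]2C(C1)=C(O[Si](C)(C)C(C)(C)C)OC[C@]23[C@@H](O[Si](CC)(CC)CC)C[C@@H](O[Si](C)(C)C(C)(C)C)C(C)(C)[C@H]3C(OC)OC
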